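The runs are simulated for an exercise, and the scatter is random.

Turn every percent of target into moles per litre before comparing runs.

| flask | solid substrate | gas phase | remark | time |
|---|---|---|---|---|
| spring | 0.42 M | 11 mM (held) | run made earlier |  |
| autumn | 0.66 M | 11 mM (held) | run made earlier |  |
| flask | 0.30 M | 11 mM (held) |  | 3.0 h |

| run | time / h | target / % |
|---|---|---|
| spring | 0.833 | 11 |
| spring | 1.00 | 12 |
| spring | 1.33 | 13 |
| spring | 1.50 | 15 |
| spring | 2.00 | 25 |
| spring | 2.50 | 27 |
| autumn | 0.833 | 7 |
| autumn | 1.00 | 7 |
| autumn | 1.33 | 8 |
| autumn | 1.50 | 9 |
| autumn | 2.00 | 13 |
| autumn | 2.50 | 17 |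

(each reading ± 2 percentage points)

- as a solid, counted per litre of solution: solid substrate
- at the start none of the gas is dissolved
- steps thought possible: starting material + dissolved gas -> target; starting material -> side product; target <-> isomer of the product; solid substrate <-> starting material; gas phase <-> dissolved gas; dissolved gas -> decomposition product
- at the start none of the solid substrate is in solution

- the best time, 3.0 h at the latest, for target
- the amount of target, in percent of the solid substrate charged, at that time

We take equal percentages in the spring and autumn runs as the zero of the scale, but at 2.50 h the spring run reads 1.59 times the autumn run, while the autumn charge is 1.57 times the spring charge, so the two runs read nearly the same target per litre, 0.113 M and 0.112 M, which, within the scatter of these readings, looks like zero order in the charge.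

We then reckon the rise twice from separate readings: from 1.00 h to 2.50 h the spring run gives 0.0420 M h⁻¹, and over the same times the autumn run gives 0.0440 M h⁻¹. These agree, so we carry their mean, 0.0430 M h⁻¹, as the molar slope, the target made per litre per hour.

Starting from the spring reading at 2.50 h and running the slope on to 3.0 h, our own reckoning gives 45.0% of the flask's charge of 0.30 M, still climbing at the limit, so we commit to 3.0 h; but both runs had a larger charge than this flask, so the slope is an assumption here.

The forecast names the same time, 3 h, and 42%, less than our 45.0%, in its words “so I shade the estimate down”.

Up to the limit of 3.0 h, the flask gives its most target at 3.00 h, namely 37.9%, beside 38.7% side product.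

    starting material + dissolved gas → target (k = 0.906 L mol⁻¹ min⁻¹)
    starting material → side product (k = 0.00462 min⁻¹)
    target ⇌ isomer of the product (K = 2.52, k = 9.77 × 10⁻⁴ min⁻¹)
    solid substrate ⇌ starting material, rate k4*(cs4 - [starting material]) while solid is left; crystals form when [starting material] > cs4 (solubility = 0.230 M, k = 0.100 min⁻¹)
    gas phase ⇌ dissolved gas, rate k5*(csat - [dissolved gas]) (kL = 0.140 min⁻¹)
    dissolved gas → decomposition product (k = 7.84 × 10⁻⁵ min⁻¹)

From 1.50 h to 3.00 h the target in the flask rose by 0.0299 M h⁻¹, slower than the molar slope of 0.0430 M h⁻¹, with solid substrate at 0% at 1.50 h. For the same charge read at 80 min, the slope gives 19.1% of the charge, and that neighbouring flask holds 20.6% target.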